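**Retrosynthetic overview**
1. The target is an 18-membered cyclophane of four benzene rings: A (OH-bearing, 1,2,4-trisubstituted), B (para-phenylene), C (OH-bearing, 1,3,4-trisubstituted) and D (meta-phenylene). They are joined A–CH2CH2–B, B–O–C, C–CH2CH2–D and D–O–A.
2. Enabling feature: C3 of ring C, which carries the ring-B oxygen, is ortho to C4–OH, and the ring-A carbon that carries the ring-D oxygen is para to the ring-A OH. Each OH is the Baeyer–Villiger/Dakin retron of a formyl group, which sits exactly where an SNAr Meisenheimer complex needs an acceptor.
3. Disconnections: both OH ⇒ CHO (double Baeyer–Villiger, last step); ring-B O–C3 of ring C ⇒ phenol + o-fluorobenzaldehyde (macrocyclic SNAr); both CH2CH2 ⇒ alkynes (two Sonogashira couplings, C–I before C–Br, then one hydrogenation); D–O–A ⇒ intermolecular SNAr.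
4. Ring order: the four benzene rings are bought, and the macrocycle is the only ring made (step 5). No protecting group is used.

Key step: step 5

Remark on the chemistry: the SMILES has no stereodescriptor and the molecule has no stereocentre. The 18-membered cyclophane is assumed to interconvert freely between its ring-flip conformers at room temperature, so it is treated as achiral and no step has to control configuration.

Step 1
Reactants: 1 3-bromo-4-fluorobenzaldehyde; 2 3-ethynylphenol
Product: 3 3-bromo-4-(3-ethynylphenoxy)benzaldehyde
Conditions: K2CO3 (1.5 equiv), DMF, 80 °C, Ar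
Reagents that add atoms: none
Why: Intermolecular SNAr, in which the fluorine of 1 is para to the formyl group and flanked by bromine, so the phenoxide of 2 should displace only fluoride while the C–Br bond (meta to CHO) and the terminal alkyne are inert to carbonate.

Step 2
Reactants: 3 3-bromo-4-(3-ethynylphenoxy)benzaldehyde; 4 2-fluoro-4-iodobenzaldehyde
Product: 5 3-bromo-4-{3-[(3-fluoro-4-formylphenyl)ethynyl]phenoxy}benzaldehyde
Conditions: PdCl2(PPh3)2 (2 mol %), CuI (4 mol %), Et3N (3 equiv), THF, rt, degassed
Reagents that add atoms: none
Why: Sonogashira coupling, in which oxidative addition at room temperature should occur only at the C–I bond of 4, so the hindered C–Br bond next to the aryloxy group is kept for step 3 and Et3N leaves the activated C–F bond alone.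

Step 3
Reactants: 5 3-bromo-4-{3-[(3-fluoro-4-formylphenyl)ethynyl]phenoxy}benzaldehyde; 6 4-ethynylphenol
Product: 7 4-{3-[(3-fluoro-4-formylphenyl)ethynyl]phenoxy}-3-[(4-hydroxyphenyl)ethynyl]benzaldehyde
Conditions: Pd(PhCN)2Cl2 (3 mol %), P(t-Bu)3 (6 mol %), CuI (2 mol %), i-Pr2NH (2 equiv), dioxane, rt, Ar
Reagents that add atoms: none
Why: Sonogashira coupling of an aryl bromide with the electron-rich Pd/P(t-Bu)3 catalyst, which works at room temperature, where the phenol is not deprotonated by the amine and cannot attack the C–F bond, and where 6 does not polymerise.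

Step 4
Reactants: 7 4-{3-[(3-fluoro-4-formylphenyl)ethynyl]phenoxy}-3-[(4-hydroxyphenyl)ethynyl]benzaldehyde
Product: 8 4-{3-[2-(3-fluoro-4-formylphenyl)ethyl]phenoxy}-3-[2-(4-hydroxyphenyl)ethyl]benzaldehyde (seco-dialdehyde)
Conditions: H2 (1 atm), 10 % Pd/C, Ph2S (cat.), EtOAc, rt
Reagents that add atoms: none
Why: Chemoselective heterogeneous hydrogenation on sulfide-poisoned Pd/C, a system known to saturate alkynes and alkenes while sparing aromatic aldehydes and aryl halides, should turn both diarylalkynes into CH2CH2 bridges in one operation.

Step 5
Reactants: 8 4-{3-[2-(3-fluoro-4-formylphenyl)ethyl]phenoxy}-3-[2-(4-hydroxyphenyl)ethyl]benzaldehyde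
Product: 9 macrocyclic dialdehyde (the target ring system with CHO in place of both OH groups)
Conditions: Cs2CO3 (3 equiv), 4 Å MS, DMSO, 95 °C, Ar, syringe-pump addition of 8 (final ≤ 2 mM)
Reagents that add atoms: none
Why: Cs2CO3 converts the only phenol (ring B) into its caesium phenoxide, which adds to the fluorine-bearing C3 of ring C to give a Meisenheimer complex whose charge is delocalised onto the oxygen of the ortho formyl group at C4, and loss of fluoride restores the arene (addition–elimination SNAr). The closest known reaction types are the macrocyclic SNAr cycloetherification of phenols onto o-nitrofluoroarenes, used for cyclophane diaryl ethers of similar size, and the intermolecular diaryl ether synthesis from 2-fluorobenzaldehydes; formyl is a somewhat weaker acceptor than nitro, which is compensated by temperature and a poorly solvated caesium phenoxide in DMSO. The one ring closed is the 18-membered cyclophane, by end-to-end attack of the chain-terminal oxygen on an sp2 ring carbon, and no stereocentre is formed. Site selectivity is built into 8: it has one O-nucleophile and one C–F bond, and the only other activated carbon (ring A, para to the second CHO) bears a much poorer leaving group (aryloxide) and could be reached by the ring-B oxygen only through an impossibly strained nine-membered paracyclophane. Ring closure should beat oligomerisation because slow addition keeps the stationary concentration very low, the ortho junction at ring A and the meta junction at ring D fold the chain, and the substitution is irreversible at this temperature. The aldehydes have no α-hydrogens and should survive dry carbonate, and DMSO is chosen over DMF so that no dimethylamine can compete for the C–F bond.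

Step 6
Reactants: 9 macrocyclic dialdehyde
Product: 11 target CNP0135015.0, via macrocyclic bis(formate) 10 (not isolated)
Conditions: mCPBA (3 equiv), CH2Cl2, 0 °C → rt; wash (aq NaHCO3/Na2S2O3), concentrate; crude taken up in MeOH, K2CO3 (cat.), rt
Reagents that add atoms: mCPBA, OOC(=O)c1cccc(Cl)c1
Why: Double Baeyer–Villiger (Dakin-type) oxidation, in which the aryl group of each Criegee adduct is made electron-rich by its ortho (ring C) or para (ring A) aryloxy substituent and should migrate in preference to hydrogen, and the two labile aryl formates are then methanolysed without touching the diaryl ethers.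

**Compound list**
1 | 3-bromo-4-fluorobenzaldehyde | O=Cc1ccc(F)c(Br)c1 | starting material
2 | 3-ethynylphenol | Oc1cccc(C#C)c1 | starting material
3 | 3-bromo-4-(3-ethynylphenoxy)benzaldehyde | O=Cc1ccc(Oc2cccc(C#C)c2)c(Br)c1 | intermediate
4 | 2-fluoro-4-iodobenzaldehyde | O=Cc1ccc(I)cc1F | starting material
5 | 3-bromo-4-{3-[(3-fluoro-4-formylphenyl)ethynyl]phenoxy}benzaldehyde | O=Cc1ccc(Oc2cccc(C#Cc3ccc(C=O)c(F)c3)c2)c(Br)c1 | intermediate
6 | 4-ethynylphenol | Oc1ccc(C#C)cc1 | starting material
7 | 4-{3-[(3-fluoro-4-formylphenyl)ethynyl]phenoxy}-3-[(4-hydroxyphenyl)ethynyl]benzaldehyde | O=Cc1ccc(Oc2cccc(C#Cc3ccc(C=O)c(F)c3)c2)c(C#Cc2ccc(O)cc2)c1 | intermediate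
8 | 4-{3-[2-(3-fluoro-4-formylphenyl)ethyl]phenoxy}-3-[2-(4-hydroxyphenyl)ethyl]benzaldehyde | O=Cc1ccc(Oc2cccc(CCc3ccc(C=O)c(F)c3)c2)c(CCc2ccc(O)cc2)c1 | intermediate
9 | macrocyclic dialdehyde (CHO on ring A para to the D–O–A oxygen, CHO on ring C ortho to the B–O–C oxygen) | O=Cc1ccc2c(c1)CCc1ccc(cc1)Oc1cc(ccc1C=O)CCc1cccc(c1)O2 | intermediate
10 | macrocyclic bis(formate) (OCHO in place of both CHO groups of 9) | O=COc1ccc2c(c1)CCc1ccc(cc1)Oc1cc(ccc1OC=O)CCc1cccc(c1)O2 | intermediate
11 | CNP0135015.0 (macrocyclic bis(bibenzyl) diether diphenol) | Oc1ccc2c(c1)CCc1ccc(cc1)Oc1cc(ccc1O)CCc1cccc(c1)O2 | target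

Total step count: 6. Longest linear sequence: 6 (from 1 or 2 to 11).

**Steps most likely to fail**

Step 5. Intermolecular etherification may overtake the fairly slow ring closure and lead to oligomerisation, and the aldehydes may slowly degrade at the temperature that formyl activation requires. The fallback closes the ring at the stilbene oxidation level and sets out from 7. Semihydrogenation (H2, Lindlar catalyst, quinoline, EtOAc, rt) should give the (Z,Z)-distilbene seco-dialdehyde F1. Its two temporary cis double bonds replace freely rotating bridges and fold the chain ends towards each other. The Cs2CO3/DMSO SNAr closure, now with a higher effective molarity and hence a lower temperature, should give the macrocyclic (Z,Z)-diene dialdehyde F2. Hydrogenation under the conditions of step 4 returns to the route at 9. Material over-reduced in the Lindlar step is 8 or a half-saturated relative and converges on 9 as well.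

Step 4. The aromatic aldehydes may be over-reduced to benzylic alcohols or methyl groups, or the reduction may stall at the stilbene stage on the poisoned catalyst. The fallback replaces catalyst control by masking and sets out from 7. Treatment with HC(OMe)3 and cat. TsOH in MeOH should give the diyne bis(dimethyl acetal) F3. An unpoisoned hydrogenation (H2, Pd/C, EtOAc with a trace of Et3N) should give the saturated bis(dimethyl acetal) F4. Aqueous HCl in THF at rt returns to the route at 8.

Step 6. Hydride instead of aryl migration at one of the two Criegee adducts would form a carboxylic acid, and the liberated electron-rich phenols may be over-oxidised. The fallback removes the migrating hydrogen and sets out from 9. MeMgBr (THF, 0 °C) should give the macrocyclic bis(1-hydroxyethyl) compound F5, a diastereomer mixture whose stereocentres are erased in the next operation. MnO2 or Dess–Martin oxidation should give the macrocyclic diacetyl compound F6. Baeyer–Villiger oxidation (mCPBA, TFA, CH2Cl2), in which aryl competes only with methyl, should give the macrocyclic bis(acetate) F7. Methanolysis (K2CO3, MeOH) returns to the route at 11.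

**Further compounds**
F1 | step 5 | (Z,Z)-distilbene seco-dialdehyde | O=Cc1ccc(Oc2cccc(/C=C\c3ccc(C=O)c(F)c3)c2)c(/C=C\c2ccc(O)cc2)c1
F2 | step 5 | macrocyclic (Z,Z)-diene dialdehyde | O=Cc1ccc2c(c1)/C=C\c1ccc(cc1)Oc1cc(ccc1C=O)/C=C\c1cccc(c1)O2
F3 | step 4 | diyne bis(dimethyl acetal) | COC(OC)c1ccc(Oc2cccc(C#Cc3ccc(C(OC)OC)c(F)c3)c2)c(C#Cc2ccc(O)cc2)c1
F4 | step 4 | saturated bis(dimethyl acetal) | COC(OC)c1ccc(Oc2cccc(CCc3ccc(C(OC)OC)c(F)c3)c2)c(CCc2ccc(O)cc2)c1
F5 | step 6 | macrocyclic bis(1-hydroxyethyl) compound (diastereomer mixture) | CC(O)c1ccc2c(c1)CCc1ccc(cc1)Oc1cc(ccc1C(C)O)CCc1cccc(c1)O2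
F6 | step 6 | macrocyclic diacetyl compound | CC(=O)c1ccc2c(c1)CCc1ccc(cc1)Oc1cc(ccc1C(C)=O)CCc1cccc(c1)O2
F7 | step 6 | macrocyclic bis(acetate) | CC(=O)Oc1ccc2c(c1)CCc1ccc(cc1)Oc1cc(ccc1OC(C)=O)CCc1cccc(c1)O2
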